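**Retrosynthetic overview**

1. Rings A and B are bought, not built: ring B comes from 2,5-dihydroxybenzaldehyde 1 (carried as its dibenzyl ether 2), ring A from 2'-hydroxy-3',4',5',6'-tetramethoxyacetophenone 3, which already holds all four ring A oxygens.
2. C2–C3 disconnection (Claisen–Schmidt condensation of 2 with 3) leads to chalcone 4.
3. O1–C2 disconnection: ring C, the only ring formed, is closed by oxidative cyclisation of 4 through flavanone 5 to the tetramethoxyflavone 6.
4. Last, one BCl3 operation removes both benzyl ethers and only the 5-O-methyl group (through 7 and 8) to give the target 9.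

Assumption: the target has no stereocentre or stereoaxis (it is achiral), so the "single enantiomer" requirement needs no stereocontrol. Compounds 1 and 3 are taken as catalogue compounds.

**Route**

Step 1
Reactants: 1 2,5-dihydroxybenzaldehyde
Product: 2 2,5-bis(benzyloxy)benzaldehyde
Conditions: BnBr (2.4 equiv), K2CO3 (3 equiv), DMF, 60 °C, N2
Reagents that add atoms: benzyl bromide, BrCc1ccccc1
Why: Williamson ether synthesis (SN2 O-alkylation of both phenoxides) masks the oxidation-prone hydroquinone as base-stable benzyl ethers; no stereocentre is formed.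

Step 2
Reactants: 2 2,5-bis(benzyloxy)benzaldehyde, 3 2'-hydroxy-3',4',5',6'-tetramethoxyacetophenone
Product: 4 (E)-3-[2,5-bis(benzyloxy)phenyl]-1-(2-hydroxy-3,4,5,6-tetramethoxyphenyl)prop-2-en-1-one
Conditions: KOH (50% aq.), EtOH, rt, 24–48 h; acidic work-up
Reagents that add atoms: none
Why: Claisen–Schmidt (crossed aldol) condensation of the methyl ketone enolate with the non-enolisable aldehyde, followed by E1cB loss of water, gives the conjugated E-enone as the thermodynamic alkene, with water as the only co-product.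

Step 3
Reactants: 4 (E)-3-[2,5-bis(benzyloxy)phenyl]-1-(2-hydroxy-3,4,5,6-tetramethoxyphenyl)prop-2-en-1-one
Product: 6 2-[2,5-bis(benzyloxy)phenyl]-5,6,7,8-tetramethoxy-4H-chromen-4-one, via 2',5'-bis(benzyloxy)-5,6,7,8-tetramethoxyflavanone 5 (not isolated)
Conditions: I2 (10 mol%), DMSO, 130 °C, 3 h
Reagents that add atoms: none
Why: Iodine-catalysed oxidative cyclisation: 6-endo oxa-Michael addition of the 2'-phenol gives racemic flavanone 5, then α-iodination and loss of HI install C2=C3 (which erases the C2 stereocentre), while DMSO reoxidises HI to I2.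

Step 4
Reactants: 6 2-[2,5-bis(benzyloxy)phenyl]-5,6,7,8-tetramethoxy-4H-chromen-4-one
Product: 9 5,2',5'-trihydroxy-6,7,8-trimethoxyflavone, via 2',5'-bis(dichloroboryloxy)-5,6,7,8-tetramethoxyflavone 7 (not isolated), via 5,2',5'-tris(dichloroboryloxy)-6,7,8-trimethoxyflavone 8 (not isolated)
Conditions: BCl3 (1 M in CH2Cl2, 6 equiv), pentamethylbenzene (6 equiv), CH2Cl2, −78 °C, 1 h, then 0 °C, 1–2 h (monitored); H2O quench
Reagents that add atoms: none
Why: Lewis-acid ether cleavage: BCl3 cleaves the benzyl aryl ethers at −78 °C with pentamethylbenzene trapping the benzyl cation by Friedel–Crafts alkylation, and on warming the boron chelated between C4=O and the peri 5-oxygen removes only that methyl (chelation-controlled demethylation), leaving the 6-, 7- and 8-methoxy groups intact.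

**Compound list**

1 | 2,5-dihydroxybenzaldehyde | O=Cc1cc(O)ccc1O | starting material
2 | 2,5-bis(benzyloxy)benzaldehyde | O=Cc1cc(OCc2ccccc2)ccc1OCc1ccccc1 | intermediate
3 | 1-(2-hydroxy-3,4,5,6-tetramethoxyphenyl)ethan-1-one (2'-hydroxy-3',4',5',6'-tetramethoxyacetophenone) | CC(=O)c1c(O)c(OC)c(OC)c(OC)c1OC | starting material
4 | (E)-3-[2,5-bis(benzyloxy)phenyl]-1-(2-hydroxy-3,4,5,6-tetramethoxyphenyl)prop-2-en-1-one | O=C(/C=C/c1cc(OCc2ccccc2)ccc1OCc1ccccc1)c1c(O)c(OC)c(OC)c(OC)c1OC | intermediate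
5 | racemic 2-[2,5-bis(benzyloxy)phenyl]-5,6,7,8-tetramethoxychroman-4-one (flavanone; C2 stereocentre, both enantiomers) | COc1c(OC)c(OC)c2c(c1OC)OC(c1cc(OCc3ccccc3)ccc1OCc1ccccc1)CC2=O | intermediate
6 | 2-[2,5-bis(benzyloxy)phenyl]-5,6,7,8-tetramethoxy-4H-chromen-4-one | COc1c(OC)c(OC)c2c(=O)cc(-c3cc(OCc4ccccc4)ccc3OCc3ccccc3)oc2c1OC | intermediate
7 | 2-[2,5-bis(dichloroboryloxy)phenyl]-5,6,7,8-tetramethoxy-4H-chromen-4-one | COc1c(OC)c(OC)c2c(=O)cc(-c3cc(OB(Cl)Cl)ccc3OB(Cl)Cl)oc2c1OC | intermediate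
8 | 2-[2,5-bis(dichloroboryloxy)phenyl]-5-(dichloroboryloxy)-6,7,8-trimethoxy-4H-chromen-4-one (boron on O5 chelated by C4=O) | COc1c(OC)c(OB(Cl)Cl)c2c(=O)cc(-c3cc(OB(Cl)Cl)ccc3OB(Cl)Cl)oc2c1OC | intermediate
9 | 5,2',5'-trihydroxy-6,7,8-trimethoxyflavone (2-(2,5-dihydroxyphenyl)-5-hydroxy-6,7,8-trimethoxy-4H-chromen-4-one) | COc1c(OC)c(O)c2c(=O)cc(-c3cc(O)ccc3O)oc2c1OC | target

**Totals**

Total step count: 4. Longest linear sequence: 4 steps (1 → 2 → 4 → 6 → 9; compound 3 enters at step 2).

**Three steps most likely to fail, with fallbacks**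

Step 4 (global BCl3 unmasking). The risks are over-demethylation at the 6-methoxy group next to the boron chelate and C-benzylation of the electron-rich hydroquinone ring. The fallback sets out from 6 and separates the two events by mechanism. Hydrogenolysis (H2, 1 atm, 10% Pd/C, EtOAc/MeOH, rt) removes both benzyl groups to give 2-(2,5-dihydroxyphenyl)-5,6,7,8-tetramethoxy-4H-chromen-4-one F5. AlCl3 in MeCN at 60 °C, followed by dilute HCl work-up, then cleaves only the chelated 5-methoxy group. The fallback comes back to the route at 9.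

Step 3 (I2/DMSO oxidative cyclisation). The risks are partial loss of benzyl groups to HI at 130 °C and iodination of the dialkoxy ring B. The fallback sets out from 4. NaOAc in refluxing EtOH closes the chalcone to flavanone 5, which is isolated this time. Soft enolisation (TMSOTf, Et3N, CH2Cl2, 0 °C) gives racemic {2-[2,5-bis(benzyloxy)phenyl]-5,6,7,8-tetramethoxy-2H-chromen-4-yl}oxy(trimethyl)silane F4. Saegusa–Ito oxidation with Pd(OAc)2 in MeCN at rt then installs the C2=C3 bond. The fallback comes back to the route at 6.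

Step 2 (Claisen–Schmidt condensation). The risks are the di-ortho-substituted, hindered ketone and the electron-rich ortho-substituted aldehyde, which can give sluggish conversion and Cannizzaro loss of 2. The fallback sets out from 2 and uses 3, and builds the C2–C3 bond by acyl transfer instead of aldol chemistry:
- Pinnick oxidation (NaClO2, NaH2PO4, 2-methylbut-2-ene, t-BuOH/H2O) gives 2,5-bis(benzyloxy)benzoic acid F1.
- Esterification with 3 (EDC·HCl, DMAP, CH2Cl2) gives 2-acetyl-3,4,5,6-tetramethoxyphenyl 2,5-bis(benzyloxy)benzoate F2.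
- Baker–Venkataraman rearrangement (KOH, pyridine, 50 °C) gives 1-[2,5-bis(benzyloxy)phenyl]-3-(2-hydroxy-3,4,5,6-tetramethoxyphenyl)propane-1,3-dione F3.
- Cyclodehydration (NaOAc, AcOH, reflux) closes ring C.

The fallback comes back to the route at 6, bypassing 4 and 5.

**Further compounds**

F1 | step 2 | 2,5-bis(benzyloxy)benzoic acid | O=C(O)c1cc(OCc2ccccc2)ccc1OCc1ccccc1
F2 | step 2 | 2-acetyl-3,4,5,6-tetramethoxyphenyl 2,5-bis(benzyloxy)benzoate | CC(=O)c1c(OC(=O)c2cc(OCc3ccccc3)ccc2OCc2ccccc2)c(OC)c(OC)c(OC)c1OC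
F3 | step 2 | 1-[2,5-bis(benzyloxy)phenyl]-3-(2-hydroxy-3,4,5,6-tetramethoxyphenyl)propane-1,3-dione | O=C(CC(=O)c1c(O)c(OC)c(OC)c(OC)c1OC)c1cc(OCc2ccccc2)ccc1OCc1ccccc1
F4 | step 3 | racemic {2-[2,5-bis(benzyloxy)phenyl]-5,6,7,8-tetramethoxy-2H-chromen-4-yl}oxy(trimethyl)silane | COc1c(OC)c(OC)c2c(c1OC)OC(c1cc(OCc3ccccc3)ccc1OCc1ccccc1)C=C2O[Si](C)(C)C
F5 | step 4 | 2-(2,5-dihydroxyphenyl)-5,6,7,8-tetramethoxy-4H-chromen-4-one | COc1c(OC)c(OC)c2c(=O)cc(-c3cc(O)ccc3O)oc2c1OC
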